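The route rests on disconnecting the bond between C7, the ring-bound 1,1-disubstituted alkene carbon, and C8, the neighbouring acyloxy carbinol carbon. This 2-substituted allylic alcohol unit is the retron of an alkenyl-metal/aldehyde addition. A catalytic asymmetric nickel/chromium (Nozaki–Hiyama–Kishi) coupling joins a carvone-derived alkenyl triflate (cyclohexane ring with the cis-epoxide already set, ketone oxygen masked as a silyl ether) to 4-methylpent-3-enal, creating the C7–C8 bond and the C8 stereocentre in one operation. Nine carbons of (R)-carvone map onto the ring, the ring methyl, C7 and the exo-methylene, which is the former acetyl methyl left after ozonolysis.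

Key step: step 7

Numbering used for orientation: ring C1 (ketone carbon of the target), C2 (methyl-bearing epoxide carbon), C3 (epoxide CH), C4 (CH2), C5 (CH bearing the side chain), C6 (CH bearing the ring angelate); side chain C7 (alkene carbon), C8 (carbinol carbon), C9 (CH2), C10 and C11 (side-chain epoxide).

Assumption: both antipodes of the oxazoline–sulfonamide ligand of step 7 are accessible from valinol, and the antipode that delivers the (8S) carbinol is identified by one trial with each.

Step 1
Reactants: 1 4-methylpent-3-en-1-ol
Product: 2 4-methylpent-3-enal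
Conditions: Dess–Martin periodinane, NaHCO3, CH2Cl2, 0 °C to rt; used at once as a solution
Reagents that add atoms: none
Why: Dess–Martin oxidation of the homoallylic primary alcohol under bicarbonate buffering should stop at the β,γ-unsaturated aldehyde without moving the alkene into conjugation.

Step 2
Reactants: 3 (R)-(−)-carvone
Product: 4 (−)-cis-carveol
Conditions: NaBH4, CeCl3·7H2O, MeOH, −78 to 0 °C
Reagents that add atoms: none
Why: Luche reduction should add hydride 1,2 and axially to the enone, giving the pseudo-equatorial C1 alcohol cis to the isopropenyl group, which is the handle that steers the next step.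

Step 3
Reactants: 4 (−)-cis-carveol
Product: 5 cis-epoxy alcohol
Conditions: VO(acac)2 (cat.), t-BuOOH, CH2Cl2, 0 °C to rt
Reagents that add atoms: tert-butyl hydroperoxide CC(C)(C)OO
Why: Vanadium-catalysed hydroxyl-directed epoxidation should deliver oxygen to the ring alkene on the face of the C1 hydroxyl, setting C2 and C3 cis to the C5 substituent, and should leave the isolated isopropenyl alkene untouched.

Step 4
Reactants: 5 cis-epoxy alcohol
Product: 6 tert-butyldimethylsilyl ether of 5
Conditions: TBSCl, imidazole, DMF, rt
Reagents that add atoms: tert-butyldimethylsilyl chloride CC(C)(C)[Si](C)(C)Cl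
Why: Standard silylation masks the C1 carbinol, the future ketone, at an oxidation level that tolerates the enolate and chromium chemistry ahead.

Step 5
Reactants: 6 tert-butyldimethylsilyl ether of 5
Product: 8 methyl ketone, via ozonide 7 (not isolated)
Conditions: O3, CH2Cl2, −78 °C; then PPh3, −78 °C to rt
Reagents that add atoms: ozone [O-][O+]=O
Why: Ozonolysis with reductive work-up cleaves the only alkene to the methyl ketone whose methyl later becomes the exo-methylene, while epoxide and silyl ether are inert to ozone.

Step 6
Reactants: 8 methyl ketone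
Product: 10 alkenyl triflate, via lithium enolate 9 (not isolated)
Conditions: LiN(iPr)2, THF, −78 °C; then N-(5-chloro-2-pyridyl)triflimide, −78 °C; NH4Cl quench
Reagents that add atoms: N-(5-chloro-2-pyridyl)bis(trifluoromethanesulfonimide) Clc1ccc(nc1)N(S(=O)(=O)C(F)(F)F)S(=O)(=O)C(F)(F)F
Why: Kinetic deprotonation by the hindered amide base at the unhindered acetyl methyl, not at the tertiary C5–H, followed by O-sulfonylation of the enolate (standard enol triflate synthesis) should give the 1-substituted vinyl triflate and leave the C5 stereocentre untouched.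

Step 7
Reactants: 10 alkenyl triflate; 2 4-methylpent-3-enal
Product: 12 (8S)-allylic alcohol, via alkenylchromium species 11 (not isolated)
Conditions: CrCl2 (15 mol%), N-[2-(4-isopropyl-4,5-dihydrooxazol-2-yl)-6-methylphenyl]methanesulfonamide (single enantiomer, 17 mol%), Et3N (17 mol%), NiCl2·(2,9-dimethyl-1,10-phenanthroline) (3 mol%), Mn powder, Zr(C5H5)2Cl2, LiCl, MeCN, rt; aqueous work-up
Reagents that add atoms: none
Why: Zerovalent nickel, formed by reduction of the NiCl2 complex, inserts into the C7–O bond of the triflate and passes the alkenyl group to trivalent chromium carrying the chiral sulfonamide; the alkenylchromium species 11 then adds to the aldehyde carbonyl of 2, Zr(C5H5)2Cl2 frees the chromium alkoxide and Mn returns chromium to the divalent state. The closest known reaction type is the catalytic asymmetric Nozaki–Hiyama–Kishi coupling of 2-substituted alkenyl halides or triflates with aliphatic aldehydes. No ring is closed. The new C8 stereocentre is set by the chiral ligand on chromium (reagent control), because the nearest resident stereocentre, C5, carries two almost equivalent CH2 branches and should exert little bias. The step needs chemoselectivity for the aldehyde and a fixed alkene position: the carbon–chromium bond sits on C7, so the former acetyl methyl becomes the exo-methylene, and because C1 is a silyl ether and not an epoxy ketone, the substrate holds nothing that the mild reductant should attack. The near-neutral medium should keep the β,γ-unsaturated aldehyde from isomerising.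

Step 8
Reactants: 12 (8S)-allylic alcohol
Product: 13 (8S)-8-angelate
Conditions: angelic acid, 2,4,6-trichlorobenzoyl chloride, Et3N, toluene, rt; then 12, 75 °C
Reagents that add atoms: angelic acid C/C=C(/C)C(=O)O
Why: Yamaguchi mixed-anhydride esterification without nucleophilic catalyst is the usual way to form angelates with little Z to E isomerisation, and it acylates the C8 oxygen with retention.

Step 9
Reactants: 13 (8S)-8-angelate
Product: 14 (8S,10R)-10,11-epoxide
Conditions: 1,2:4,5-di-O-isopropylidene-β-D-erythro-2,3-hexodiulo-2,6-pyranose (30 mol%), Oxone (2KHSO5·KHSO4·K2SO4), K2CO3, Bu4NHSO4, Na2B4O7 buffer, MeCN–dimethoxymethane–H2O, 0 °C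
Reagents that add atoms: potassium peroxymonosulfate [K+].[O-]S(=O)(=O)OO
Why: In this Shi epoxidation the chiral dioxirane should react fastest with the electron-rich trisubstituted alkene (the 1,1-disubstituted allylic ester alkene and the conjugated angelate alkene are deactivated), and the D-fructose-derived ketone should give the (10R) epoxide by reagent control.

Step 10
Reactants: 14 (8S,10R)-10,11-epoxide
Product: 15 C1 alcohol
Conditions: Bu4NF, AcOH, THF, 0 °C to rt
Reagents that add atoms: none
Why: Fluoride-mediated desilylation, buffered with acetic acid, should free the C1 hydroxyl without touching the angelate or the two epoxides.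

Step 11
Reactants: 15 C1 alcohol
Product: 16 epoxy ketone
Conditions: Dess–Martin periodinane, NaHCO3, CH2Cl2, rt
Reagents that add atoms: none
Why: Buffered Dess–Martin oxidation should convert the secondary epoxy alcohol into the α,β-epoxy ketone under neutral conditions that affect no stereocentre.

Step 12
Reactants: 16 epoxy ketone
Product: 18 (6S)-α-hydroxy ketone, via sodium enolate 17 (not isolated)
Conditions: NaN(SiMe3)2, THF, −78 °C; then 2-(phenylsulfonyl)-3-phenyloxaziridine, −78 °C; NH4Cl quench
Reagents that add atoms: 2-(phenylsulfonyl)-3-phenyloxaziridine O=S(=O)(c1ccccc1)N1OC1c1ccccc1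
Why: Enolate hydroxylation with an N-sulfonyloxaziridine: the ketone can enolise only toward C6 because C2 is quaternary, and the oxidant should approach the enolate face opposite to both the C5 side chain and the ring epoxide, giving the 6-hydroxyl trans to the side chain.

Step 13
Reactants: 18 (6S)-α-hydroxy ketone
Product: 19 CNP0247177.2 (target)
Conditions: angelic acid, 2,4,6-trichlorobenzoyl chloride, Et3N, toluene, rt; filter; then 18, 75 °C
Reagents that add atoms: angelic acid C/C=C(/C)C(=O)O
Why: A second Yamaguchi esterification should acylate the secondary α-ketol oxygen with retention at C6 and with the Z geometry of the acyl group preserved.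

Compound list
1 | 4-methylpent-3-en-1-ol | CC(C)=CCCO | starting material
2 | 4-methylpent-3-enal | CC(C)=CCC=O | intermediate
3 | (R)-(−)-carvone, (5R)-2-methyl-5-(prop-1-en-2-yl)cyclohex-2-en-1-one | C=C(C)[C@@H]1CC=C(C)C(=O)C1 | starting material
4 | (−)-cis-carveol, (1R,5R)-2-methyl-5-(prop-1-en-2-yl)cyclohex-2-en-1-ol, hydroxyl cis to isopropenyl | C=C(C)[C@@H]1CC=C(C)[C@H](O)C1 | intermediate
5 | cis-epoxy alcohol, (1R,2R,4S,6S)-1-methyl-4-(prop-1-en-2-yl)-7-oxabicyclo[4.1.0]heptan-2-ol; hydroxyl, epoxide oxygen and isopropenyl on the same ring face | C=C(C)[C@@H]1C[C@@H]2O[C@]2(C)[C@H](O)C1 | intermediate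
6 | tert-butyldimethylsilyl ether of 5 | C=C(C)[C@@H]1C[C@@H]2O[C@]2(C)[C@H](O[Si](C)(C)C(C)(C)C)C1 | intermediate
7 | ozonide of 6 (3-methyl-1,2,4-trioxolan-3-yl group at C5, configuration at the trioxolane carbon undefined) | CC1(OCOO1)[C@@H]1C[C@@H]2O[C@]2(C)[C@H](O[Si](C)(C)C(C)(C)C)C1 | intermediate
8 | methyl ketone: acetyl at C5; silyloxy group, epoxide oxygen and acetyl on the same ring face | CC(=O)[C@@H]1C[C@@H]2O[C@]2(C)[C@H](O[Si](C)(C)C(C)(C)C)C1 | intermediate
9 | lithium enolate of 8 (terminal enolate of the acetyl group) | C=C([O-])[C@@H]1C[C@@H]2O[C@]2(C)[C@H](O[Si](C)(C)C(C)(C)C)C1.[Li+] | intermediate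
10 | alkenyl triflate: 1-(trifluoromethylsulfonyloxy)vinyl group at C5 | C=C(OS(=O)(=O)C(F)(F)F)[C@@H]1C[C@@H]2O[C@]2(C)[C@H](O[Si](C)(C)C(C)(C)C)C1 | intermediate
11 | alkenylchromium species from 10 (drawn as the dichloride, chiral ligand on chromium not drawn) | C=C([Cr](Cl)Cl)[C@@H]1C[C@@H]2O[C@]2(C)[C@H](O[Si](C)(C)C(C)(C)C)C1 | intermediate
12 | (8S)-allylic alcohol: C7 exo-methylene, C8 hydroxyl, 4-methylpent-3-enyl terminus, ring as in 6 | C=C([C@H](CC=C(C)C)O)[C@@H]1C[C@@H]2O[C@]2(C)[C@H](O[Si](C)(C)C(C)(C)C)C1 | intermediate
13 | (8S)-8-angelate [(Z)-2-methylbut-2-enoate] of 12 | C=C([C@H](CC=C(C)C)OC(=O)/C(C)=C\C)[C@@H]1C[C@@H]2O[C@]2(C)[C@H](O[Si](C)(C)C(C)(C)C)C1 | intermediate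
14 | (8S,10R)-10,11-epoxide of 13 | C=C([C@H](C[C@H]1OC1(C)C)OC(=O)/C(C)=C\C)[C@@H]1C[C@@H]2O[C@]2(C)[C@H](O[Si](C)(C)C(C)(C)C)C1 | intermediate
15 | C1 alcohol (desilylated 14) | C=C([C@H](C[C@H]1OC1(C)C)OC(=O)/C(C)=C\C)[C@@H]1C[C@@H]2O[C@]2(C)[C@H](O)C1 | intermediate
16 | epoxy ketone: C1 ketone, cis-2,3-epoxide, C6 methylene | C=C([C@H](C[C@H]1OC1(C)C)OC(=O)/C(C)=C\C)[C@@H]1C[C@@H]2O[C@]2(C)C(=O)C1 | intermediate
17 | sodium enolate of 16 (C1–C6 enolate) | C=C([C@H](C[C@H]1OC1(C)C)OC(=O)/C(C)=C\C)[C@@H]1C[C@@H]2O[C@]2(C)C([O-])=C1.[Na+] | intermediate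
18 | (6S)-α-hydroxy ketone: 6-hydroxyl trans to the C5 side chain and to the ring epoxide | C=C([C@H](C[C@H]1OC1(C)C)OC(=O)/C(C)=C\C)[C@@H]1C[C@@H]2O[C@]2(C)C(=O)[C@H]1O | intermediate
19 | CNP0247177.2: 6,8-bis-angelate, ring stereocentres C2, C3, C5, C6 all S, side chain 8S,10R | C=C([C@H](C[C@H]1OC1(C)C)OC(=O)/C(C)=C\C)[C@@H]1C[C@@H]2O[C@]2(C)C(=O)[C@H]1OC(=O)/C(C)=C\C | target

Total step count: 13. Longest linear sequence: 12 steps (steps 2 to 13, from (R)-carvone 3 to 19).

Steps most likely to fail

Step 7. The ligand on chromium may fail to override the substrate, so that the aldehyde is attacked with poor facial selectivity; nickel-mediated dimerisation of the triflate or drift of the aldehyde into conjugation may also lower conversion. The fallback sets out from 10 and comes back at 12, and moves stereocontrol from the carbon–carbon bond formation to a ketone reduction. The same nickel/chromium coupling of 10 with 2 is run with achiral 2,2'-bipyridyl in place of the chiral ligand and should give the C8-epimeric alcohol mixture F1. Dess–Martin oxidation should give the cross-conjugated enone F2. Corey–Bakshi–Shibata reduction of F2 with the (R)-B-methyl oxazaborolidine and catecholborane, in which the 1-substituted vinyl group should act as the large group, should return (8S)-12 under reagent control.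

Step 12. The free sodium enolate may transfer the C8 angeloyl group to C6 through a six-membered transition state, may add to the sulfonimine by-product, or may be oxidised with poor facial selectivity. The fallback sets out from 16 and comes back at 18, and replaces enolate oxidation by a Rubottom oxidation. Compound 16 is deprotonated with NaN(SiMe3)2 in the presence of Me3SiCl (internal quench, so the enolate is trapped as it forms) to give the trimethylsilyl enol ether F3. Dimethyldioxirane in acetone at −78 °C should attack the electron-rich enol ether from the face opposite to the C5 side chain and, after silyl migration, give the α-silyloxy ketone F4. Dilute citric acid in MeOH should then cleave F4 to 18.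

Step 13. Acylation of the hindered α-ketol at 75 °C may be slow and may be accompanied by Z to E isomerisation of the acyl group, an acyloin shift, or chloride opening of an epoxide. The fallback sets out from 18 and comes back at 19, and builds the angelate alkene in place. Compound 18 is esterified at rt with 2-[bis(2,2,2-trifluoroethoxy)phosphoryl]propanoic acid (N,N'-dicyclohexylcarbodiimide, 4-dimethylaminopyridine, CH2Cl2; the acid has no isomerisable alkene, so nucleophilic catalysis is allowed) to give the phosphonate ester F5. Still–Gennari olefination of F5 with KN(SiMe3)2, 18-crown-6 and acetaldehyde in THF at −78 °C should form the Z-trisubstituted alkene and give 19.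

Further compounds
F1 | step 7 | C8-epimeric mixture of allylic alcohol 12 | C=C(C(O)CC=C(C)C)[C@@H]1C[C@@H]2O[C@]2(C)[C@H](O[Si](C)(C)C(C)(C)C)C1
F2 | step 7 | C8 enone (2-substituted vinyl ketone) | C=C(C(=O)CC=C(C)C)[C@@H]1C[C@@H]2O[C@]2(C)[C@H](O[Si](C)(C)C(C)(C)C)C1
F3 | step 12 | trimethylsilyl enol ether of 16 | C=C([C@H](C[C@H]1OC1(C)C)OC(=O)/C(C)=C\C)[C@@H]1C[C@@H]2O[C@]2(C)C(O[Si](C)(C)C)=C1
F4 | step 12 | 6-trimethylsilyloxy ketone (trimethylsilyl ether of 18) | C=C([C@H](C[C@H]1OC1(C)C)OC(=O)/C(C)=C\C)[C@@H]1C[C@@H]2O[C@]2(C)C(=O)[C@H]1O[Si](C)(C)C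
F5 | step 13 | 6-O-[2-bis(2,2,2-trifluoroethoxy)phosphorylpropanoyl] ester of 18 | C=C([C@H](C[C@H]1OC1(C)C)OC(=O)/C(C)=C\C)[C@@H]1C[C@@H]2O[C@]2(C)C(=O)[C@H]1OC(=O)C(C)P(=O)(OCC(F)(F)F)OCC(F)(F)F
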